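**Retrosynthetic overview**
1. The strategy rests on ring E (C7, C8, C14, spiro carbon C4', carbinol carbon C10'). Quaternary C4' holds arene carbon C14 on the cyclopropane face of the thujane, and C10' lies beta to the C6 ketone through C7. Together these mark the aldol of an alpha-aryl aldehyde that a 1,2-aryl shift can deliver.
2. Disconnections: the hydroxy quinone methide goes back to the 11,12-catechol (oxidation, tautomerisation through H-7). The C7-C10' bond is cut by an intramolecular Mukaiyama aldol, and the C14-C4' bond by a retro semipinacol aryl shift to a chlorohydrin. The C14-C10' bond comes from a C14 aryllithium and an alpha-chloro aldehyde.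
3. Fragment 1 comes from (+)-carnosic acid: C20 acid to methyl, bromide at C14, C6 ketone through the 6-ene, C5 epimerised to the cis fusion. Fragment 2 comes from (+)-sabinene by hydroboration, oxidation and face-selective chlorination.
4. Ring order: rings A, B, C and the bicyclo[3.1.0]hexane are bought intact. Ring E is the only ring made, and it is made last.

Key step: step 15

Numbering: abietane numbers are used for the diterpene half and primed thujane numbers for the monoterpene half. C1' bears isopropyl, C4' is the spiro carbon, C5' the cyclopropane CH, C6' the cyclopropane CH2 and C10' the carbinol carbon. Alpha and beta refer to the usual abietane drawing with C20 beta.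
Assumption: the bought (+)-carnosic acid and (+)-sabinene are single enantiomers, so C10, C1' and C5', which no step touches, fix the absolute configuration.

**Step 1**
Reactants: 1 (+)-carnosic acid
Product: 2 benzyl 11,12-bis(benzyloxy)abieta-8,11,13-trien-20-oate
Conditions: BnBr (4 equiv), K2CO3, n-Bu4NI (cat.), degassed DMF, argon, 50 °C
Reagents that add atoms: benzyl bromide, BrCc1ccccc1
Why: Williamson-type O-alkylation of the two phenoxides and the carboxylate in one operation; oxygen is kept out because the catecholate is easily oxidised, and no stereocentre is involved.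

**Step 2**
Reactants: 2 benzyl 11,12-bis(benzyloxy)abieta-8,11,13-trien-20-oate
Product: 3 11,12-bis(benzyloxy)abieta-8,11,13-trien-20-ol
Conditions: LiAlH4, THF, reflux; H2O, aq NaOH work-up
Reagents that add atoms: none
Why: LiAlH4 reduction of the hindered neopentyl benzyl ester to the primary C20 alcohol, to which aryl benzyl ethers and the arene are inert.

**Step 3**
Reactants: 3 11,12-bis(benzyloxy)abieta-8,11,13-trien-20-ol
Product: 4 11,12-bis(benzyloxy)abieta-8,11,13-trien-20-al
Conditions: Dess-Martin periodinane, CH2Cl2, rt
Reagents that add atoms: none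
Why: Dess-Martin oxidation stops at the aldehyde and never makes C20 a leaving-group centre, so the Wagner-Meerwein ring enlargement that C20 sulfonates of this skeleton undergo is avoided.

**Step 4**
Reactants: 4 11,12-bis(benzyloxy)abieta-8,11,13-trien-20-al
Product: 6 11,12-bis(benzyloxy)abieta-8,11,13-triene, via C20 hydrazone 5 (not isolated)
Conditions: N2H4·H2O (excess), n-BuOH, 115 °C; evaporate; t-BuOK, DMSO, argon, 25 → 70 °C
Reagents that add atoms: hydrazine, NN (its nitrogen stands in 5 only and leaves as N2)
Why: Wolff-Kishner reduction run on the preformed hydrazone with t-BuOK in DMSO, so that no free non-enolisable alpha-aryl aldehyde is left to be deformylated by base and the aryl benzyl ethers are spared the roughly 200 °C of the glycol procedure; C10 keeps its configuration because only C20 reacts.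

**Step 5**
Reactants: 6 11,12-bis(benzyloxy)abieta-8,11,13-triene
Product: 7 14-bromo-11,12-bis(benzyloxy)abieta-8,11,13-triene
Conditions: NBS, MeCN, dark, 0 °C → rt
Reagents that add atoms: N-bromosuccinimide, O=C1CCC(=O)N1Br
Why: Electrophilic aromatic bromination: C14 is the only unsubstituted carbon of ring C and lies para to the C11 oxygen, while the polar solvent and darkness hold back radical bromination at C7 and at the benzyl CH2 groups.

**Step 6**
Reactants: 7 14-bromo-11,12-bis(benzyloxy)abieta-8,11,13-triene
Product: 8 14-bromo-11,12-bis(benzyloxy)abieta-6,8,11,13-tetraene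
Conditions: DDQ, 1,4-dioxane, reflux
Reagents that add atoms: none
Why: DDQ dehydrogenation: hydride leaves benzylic C7, whose cation is stabilised by the para C12 oxygen, and loss of H-6 gives the styrene-type 6-ene without touching C5.

**Step 7**
Reactants: 8 14-bromo-11,12-bis(benzyloxy)abieta-6,8,11,13-tetraene
Product: 9 14-bromo-11,12-bis(benzyloxy)-6alpha,7alpha-epoxyabieta-8,11,13-triene
Conditions: mCPBA, NaHCO3 (buffer), CH2Cl2, 0 °C; used crude
Reagents that add atoms: 3-chloroperbenzoic acid, OOC(=O)c1cccc(Cl)c1
Why: Prilezhaev epoxidation of the electron-rich styrene from the alpha face, the beta face being screened by the axial C20 and C19 methyl groups; the two new centres are transient and vanish in step 8.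

**Step 8**
Reactants: 9 14-bromo-11,12-bis(benzyloxy)-6alpha,7alpha-epoxyabieta-8,11,13-triene
Product: 10 14-bromo-11,12-bis(benzyloxy)abieta-8,11,13-trien-6-one (H-5 alpha; rings A and B trans-fused)
Conditions: BF3·OEt2 (0.1 equiv), CH2Cl2, −20 °C
Reagents that add atoms: none
Why: Meinwald rearrangement: the Lewis acid opens the epoxide at benzylic C7 and H-6 shifts to C7, which places the carbonyl at C6 and leaves H-5 alpha.

**Step 9**
Reactants: 10 14-bromo-11,12-bis(benzyloxy)abieta-8,11,13-trien-6-one
Product: 11 14-bromo-11,12-bis(benzyloxy)-5-epi-abieta-8,11,13-trien-6-one (H-5 beta; rings A and B cis-fused)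
Conditions: NaOMe (0.3 equiv), degassed MeOH-THF, argon, 40 °C; chromatography, recovered 10 resubmitted
Reagents that add atoms: none
Why: Epimerisation through the C5 enolate under thermodynamic control; the cis-fused ketone is expected, though not proven for this compound, to be favoured because it relieves the 1,3-diaxial C19/C20 methyl contact and the crowding between the C4 methyl groups and the C6 carbonyl, and C10 serves as the fixed reference centre.

**Step 10**
Reactants: 11 14-bromo-11,12-bis(benzyloxy)-5-epi-abieta-8,11,13-trien-6-one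
Product: 13 14-bromo-11,12-bis(benzyloxy)-6-(tert-butyldimethylsilyloxy)-5-epi-abieta-6,8,11,13-tetraene (fragment 1), via potassium enolate 12 (not isolated)
Conditions: KN(SiMe3)2, THF, −78 °C (ketone added to the base); TBSCl, −78 → 0 °C
Reagents that add atoms: tert-butyldimethylsilyl chloride, CC(C)(C)[Si](C)(C)Cl; potassium bis(trimethylsilyl)amide, C[Si](C)(C)[N-][Si](C)(C)C.[K+] (potassium stands in 12 only)
Why: Irreversible deprotonation with a bulky amide takes the benzylic and less hindered H-7 (this enolate is also the conjugated one) and O-silylation traps it, whereas H-5 between two quaternary carbons is not removed, so the cis fusion is kept.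

**Step 11**
Reactants: 14 (+)-sabinene (1R,5R)
Product: 16 thujan-10-ol (CH2OH syn to the cyclopropane CH2; H-4' anti), via tris(thujan-10-yl)borane 15 (not isolated)
Conditions: BH3·THF, THF, 0 °C → rt; aq NaOH, H2O2, 0 °C → rt
Reagents that add atoms: hydrogen peroxide, OO; borane (as BH3·THF), B (boron stands in 15 only)
Why: Anti-Markovnikov syn hydroboration puts boron on C10' and hydrogen on C4' from the face away from the cyclopropane CH2, and the oxidation places oxygen where boron was; the C4' centre is provisional since step 13 flattens it.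

**Step 12**
Reactants: 16 thujan-10-ol
Product: 17 thujan-10-al (1-isopropylbicyclo[3.1.0]hexane-4-carbaldehyde; major C4' epimer with CHO syn to the cyclopropane CH2)
Conditions: Dess-Martin periodinane, CH2Cl2, rt
Reagents that add atoms: none
Why: Dess-Martin oxidation of the primary alcohol under near-neutral conditions that leave the acid-sensitive cyclopropane alone; partial epimerisation at C4' would be harmless.

**Step 13**
Reactants: 17 thujan-10-al
Product: 18 4-chlorothujan-10-al (chlorine anti to the cyclopropane CH2; CHO syn; fragment 2)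
Conditions: NCS, pyrrolidine (0.2 equiv), CH2Cl2, 0 °C
Reagents that add atoms: N-chlorosuccinimide, O=C1CCC(=O)N1Cl
Why: Enamine-catalysed alpha-chlorination: both C4' epimers merge in the planar enamine, N-chlorosuccinimide delivers chlorine to the face away from the cyclopropane CH2, and the resulting quaternary C4' can no longer epimerise; no cation is formed at C4', so the cyclopropane stays closed.

**Step 14**
Reactants: 13 fragment 1 enol silane bromide; 18 4-chlorothujan-10-al
Product: 20 chlorohydrin with C14 bonded to carbinol carbon C10' (both C10' epimers; chlorine at C4' anti to the cyclopropane CH2), via C14 aryllithium 19 (not isolated)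
Conditions: t-BuLi (2.0 equiv), Et2O, −78 °C; 18, −78 °C; AcOH in Et2O, −78 °C; cold pH 7 work-up, used crude
Reagents that add atoms: tert-butyllithium, [Li]C(C)(C)C (lithium stands in 19 only)
Why: Bromine-lithium exchange is faster at −78 °C than any attack on the benzyl ethers or the bulky enol silane, and the aryllithium adds 1,2 to the non-enolisable alpha-chloro aldehyde; the cold acidic quench forestalls epoxide closure of the lithium carbinolate, C4' is untouched, and the C10' configuration is immaterial because both epimers give the same aldehyde in step 15.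

**Step 15**
Reactants: 20 chlorohydrin
Product: 22 ring E aldol as its 11,12-dibenzyl ether (H-5 beta; H-7 alpha; 10'-OH alpha; C14 on the cyclopropane face of C4'), via aluminium-bound alpha-aryl aldehyde 21 (not isolated)
Conditions: Me2AlCl (3 equiv, hexanes), CH2Cl2, −78 → −20 °C; aq NaHCO3 / KNaC4H4O6 (potassium sodium tartrate)
Reagents that add atoms: none
Why: Me2AlCl converts the carbinol into an aluminium alkoxide with loss of methane and further reagent pulls on the tertiary C4'-Cl bond; in the rotamer that holds C14 antiperiplanar to chlorine the electron-rich arene (ipso C14 para to the C11 oxygen) bridges as a phenonium ion and moves from C10' to C4' while the oxygen pushes, which makes the C14-C4' bond and leaves C10' as an aluminium-bound aldehyde without alpha hydrogen (21). The closest known reaction types are the halohydrin semipinacol (semihydrobenzoin-type) rearrangement, its organoaluminium-promoted version on beta-sulfonyloxy alcohols, and the intramolecular Mukaiyama aldol; each is established, but their combination in one flask on this substrate is untested. Ring E then closes by attack of enol silane carbon C7 on C10', a 5-(enolexo)-exo-trig aldol that the Baldwin rules allow and that gives a ring peri-fused across C7-C8-C14; the silyl group leaves as its chloride and the aldolate is freed on work-up. C4' is controlled by inversion at the migration terminus: chlorine lies anti to the cyclopropane, so C14 must arrive on the cyclopropane face, and both C10' epimers of 20 converge. C7 should be attacked on its beta face because ring A of the cis-fused system folds under the alpha face, and at C10' the aluminium-bearing oxygen should take the outward pseudo-equatorial place of the forming envelope, away from ring B and the silyloxy group, which gives the alpha hydroxyl cis to C5'; this is the least secure centre, whereas C7 is erased in step 17. The step needs the aryl shift to outrun hydride shift, opening of the cyclopropylcarbinyl system, epoxide closure and direct attack of C7 on C4'; the substrate answers with the best migrating group present, set up for a concerted anti displacement at a tertiary terminus, and the reagent with its oxophilicity, its proton scavenging and the low temperature.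

**Step 16**
Reactants: 22 ring E aldol dibenzyl ether
Product: 23 free 11,12-catechol (all centres as in 22)
Conditions: H2 (1 atm), 10% Pd/C, EtOAc, rt; filtered under argon and used at once
Reagents that add atoms: none
Why: Hydrogenolysis of the two aryl benzyl ethers; at 1 atm in a neutral solvent the C6 ketone, the non-benzylic C10' alcohol and the cyclopropane should persist, and the absence of acid and base guards the beta-hydroxy ketone against dehydration and retro-aldol cleavage.

**Step 17**
Reactants: 23 free 11,12-catechol
Product: 25 target CNP0178265.2 (11-hydroxy-12-oxo-7,9(11),13-triene quinone methide), via 11,12-quinone 24 (not isolated)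
Conditions: Ag2O, Et2O, dark, rt; filtration through a short silica pad
Reagents that add atoms: none
Why: Ag2O dehydrogenates the catechol to the 11,12-quinone, whose H-7 is alpha to the C6 ketone and gamma to the C11 carbonyl through C8=C9 and therefore moves to O-11 (prototropic shift, as in taxodione-type 6-oxo catechols), giving the 7,9(11),13-triene; this erases C7, and the neutral, brief treatment leaves C5, C10' and the other centres as they are.

**Compound list**
1 | (+)-carnosic acid (H-5 alpha, C20 carboxyl beta) | CC(C)c1cc2CC[C@H]3C(C)(C)CCC[C@]3(C(=O)O)c2c(O)c1O | starting material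
2 | benzyl 11,12-bis(benzyloxy)abieta-8,11,13-trien-20-oate | CC(C)c1cc2CC[C@H]3C(C)(C)CCC[C@]3(C(=O)OCc3ccccc3)c2c(OCc2ccccc2)c1OCc1ccccc1 | intermediate
3 | 11,12-bis(benzyloxy)abieta-8,11,13-trien-20-ol | CC(C)c1cc2CC[C@H]3C(C)(C)CCC[C@]3(CO)c2c(OCc2ccccc2)c1OCc1ccccc1 | intermediate
4 | 11,12-bis(benzyloxy)abieta-8,11,13-trien-20-al | CC(C)c1cc2CC[C@H]3C(C)(C)CCC[C@]3(C=O)c2c(OCc2ccccc2)c1OCc1ccccc1 | intermediate
5 | (E)-hydrazone of 4 (not isolated) | CC(C)c1cc2CC[C@H]3C(C)(C)CCC[C@]3(/C=N/N)c2c(OCc2ccccc2)c1OCc1ccccc1 | intermediate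
6 | 11,12-bis(benzyloxy)abieta-8,11,13-triene | CC(C)c1cc2CC[C@H]3C(C)(C)CCC[C@]3(C)c2c(OCc2ccccc2)c1OCc1ccccc1 | intermediate
7 | 14-bromo-11,12-bis(benzyloxy)abieta-8,11,13-triene | CC(C)c1c(Br)c2CC[C@H]3C(C)(C)CCC[C@]3(C)c2c(OCc2ccccc2)c1OCc1ccccc1 | intermediate
8 | 14-bromo-11,12-bis(benzyloxy)abieta-6,8,11,13-tetraene | CC(C)c1c(Br)c2C=C[C@H]3C(C)(C)CCC[C@]3(C)c2c(OCc2ccccc2)c1OCc1ccccc1 | intermediate
9 | 14-bromo-11,12-bis(benzyloxy)-6alpha,7alpha-epoxyabieta-8,11,13-triene | CC(C)c1c(Br)c2[C@@H]4O[C@@H]4[C@H]3C(C)(C)CCC[C@]3(C)c2c(OCc2ccccc2)c1OCc1ccccc1 | intermediate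
10 | 14-bromo-11,12-bis(benzyloxy)abieta-8,11,13-trien-6-one (H-5 alpha, trans-fused) | CC(C)c1c(Br)c2CC(=O)[C@H]3C(C)(C)CCC[C@]3(C)c2c(OCc2ccccc2)c1OCc1ccccc1 | intermediate
11 | 14-bromo-11,12-bis(benzyloxy)-5-epi-abieta-8,11,13-trien-6-one (H-5 beta, cis-fused) | CC(C)c1c(Br)c2CC(=O)[C@@H]3C(C)(C)CCC[C@]3(C)c2c(OCc2ccccc2)c1OCc1ccccc1 | intermediate
12 | potassium 6-en-6-olate of 11 (not isolated) | CC(C)c1c(Br)c2C=C([O-])[C@@H]3C(C)(C)CCC[C@]3(C)c2c(OCc2ccccc2)c1OCc1ccccc1.[K+] | intermediate
13 | C6 tert-butyldimethylsilyl enol ether of 11 (6-ene, fragment 1) | CC(C)c1c(Br)c2C=C(O[Si](C)(C)C(C)(C)C)[C@@H]3C(C)(C)CCC[C@]3(C)c2c(OCc2ccccc2)c1OCc1ccccc1 | intermediate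
14 | (+)-sabinene, (1R,5R) | C=C1CC[C@]2(C(C)C)C[C@@H]21 | starting material
15 | tris(thujan-10-yl)borane (not isolated) | B(C[C@@H]1CC[C@]2(C(C)C)C[C@@H]21)(C[C@@H]1CC[C@]2(C(C)C)C[C@@H]21)C[C@@H]1CC[C@]2(C(C)C)C[C@@H]21 | intermediate
16 | thujan-10-ol (CH2OH syn to the cyclopropane CH2) | OC[C@@H]1CC[C@]2(C(C)C)C[C@@H]21 | intermediate
17 | thujan-10-al (major C4' epimer, CHO syn to the cyclopropane CH2) | O=C[C@@H]1CC[C@]2(C(C)C)C[C@@H]21 | intermediate
18 | 4-chlorothujan-10-al (Cl anti to the cyclopropane CH2, fragment 2) | O=C[C@]1(Cl)CC[C@]2(C(C)C)C[C@@H]21 | intermediate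
19 | C14 aryllithium from 13 (not isolated) | CC(C)c1c([Li])c2C=C(O[Si](C)(C)C(C)(C)C)[C@@H]3C(C)(C)CCC[C@]3(C)c2c(OCc2ccccc2)c1OCc1ccccc1 | intermediate
20 | chlorohydrin, C14-C10'(OH)-C4'(Cl), both C10' epimers | CC(C)c1c(C(O)[C@]3(Cl)CC[C@]4(C(C)C)C[C@@H]43)c2C=C(O[Si](C)(C)C(C)(C)C)[C@@H]3C(C)(C)CCC[C@]3(C)c2c(OCc2ccccc2)c1OCc1ccccc1 | intermediate
21 | alpha-aryl aldehyde, C14 on quaternary C4' (cyclopropane face), drawn free of aluminium (not isolated) | CC(C)c1c([C@]3(C=O)CC[C@]4(C(C)C)C[C@@H]43)c2C=C(O[Si](C)(C)C(C)(C)C)[C@@H]3C(C)(C)CCC[C@]3(C)c2c(OCc2ccccc2)c1OCc1ccccc1 | intermediate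
22 | ring E aldol, 11,12-dibenzyl ether (H-7 alpha, 10'-OH alpha) | CC(C)c1c2c3[C@H](C(=O)[C@@H]4C(C)(C)CCC[C@]4(C)c3c(OCc3ccccc3)c1OCc1ccccc1)[C@@H](O)[C@]21CC[C@]2(C(C)C)C[C@@H]21 | intermediate
23 | free 11,12-catechol | CC(C)c1c2c3[C@H](C(=O)[C@@H]4C(C)(C)CCC[C@]4(C)c3c(O)c1O)[C@@H](O)[C@]21CC[C@]2(C(C)C)C[C@@H]21 | intermediate
24 | 11,12-quinone (not isolated) | CC(C)C1=C2C=3[C@H](C(=O)[C@@H]4C(C)(C)CCC[C@]4(C)C=3C(=O)C1=O)[C@@H](O)[C@]21CC[C@]2(C(C)C)C[C@@H]21 | intermediate
25 | CNP0178265.2 | CC(C)C1=C2C3=C(C(=O)[C@@H]4C(C)(C)CCC[C@]4(C)C3=C(O)C1=O)[C@@H](O)[C@]21CC[C@]2(C(C)C)C[C@@H]21 | target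

**Step count**
Total: 17 steps. Longest linear sequence: 14 steps (steps 1-10 and 14-17).

**Steps most likely to fail**

Step 15.
- What may go wrong: ionisation of the tertiary cyclopropylcarbinyl chloride may run ahead of aryl bridging. That would open the way to cyclopropane opening, hydride shift or attack of C7 on C4'. The facial course at C10' may also be poor.
- Fallback, from 20 back to 22: the two events are taken apart, and the shift is driven by alkoxide push instead of Lewis-acid pull.
- EtMgBr in toluene converts 20 into the bromomagnesium carbinolate F1. On warming, F1 undergoes the classical halomagnesium chlorohydrin rearrangement with the same inversion at C4'.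
- Without a free Lewis acid the enol silane is a spectator, so 21 can be isolated and purified.
- A separate Mukaiyama aldol (BF3·OEt2, CH2Cl2, −78 °C) then closes ring E to 22. Its promoter and temperature can be chosen for C10' alone.

Step 9.
- What may go wrong: the equilibrium may lie on the trans side, so that each pass returns little cis-fused ketone.
- Fallback, from 10 back to 25: C5 is left alone until the end, and 10 is taken through the operations of steps 10 and 14-17.
- This leads through the potassium enolate F2 to the trans-fused enol silane F3, and through the aryllithium F4 to the trans-fused chlorohydrin F5. It continues through the aldehyde F6 to the trans-fused aldol F7, then to the trans-fused catechol F8, and through the quinone F9 to the 5-alpha-H quinone methide F10.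
- In F10, C7 is sp2, H-5 is the only enolisable hydrogen and ring B is flattened over C6-C9, so a different equilibrium applies.
- DBU (2 equiv, toluene, argon, rt) then equilibrates C5 alone. The epimers are separated and F10 is recycled.

Step 13.
- What may go wrong: enamine formation from the alpha-branched aldehyde may be slow, the amine may be consumed by N-chlorination, and the facial selectivity at C4' may be insufficient. C4' carries the whole spiro configuration.
- Fallback, from 17 back to 18: catalysis is replaced by a preformed enol derivative.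
- TMSCl, NaI and Et3N in MeCN give the trimethylsilyl enol ether F11. This is chlorinated with NCS in CH2Cl2 at −78 °C in an amine-free medium, where the lower temperature should sharpen the bias for the open face.
- Since C4' of 18 cannot epimerise, a minor epimer can be removed by chromatography.

**Further compounds**
F1 | step 15 | bromomagnesium carbinolate of 20 | CC(C)c1c(C(O[Mg]Br)[C@]3(Cl)CC[C@]4(C(C)C)C[C@@H]43)c2C=C(O[Si](C)(C)C(C)(C)C)[C@@H]3C(C)(C)CCC[C@]3(C)c2c(OCc2ccccc2)c1OCc1ccccc1
F2 | step 9 | potassium 6-en-6-olate of 10 (H-5 alpha) | CC(C)c1c(Br)c2C=C([O-])[C@H]3C(C)(C)CCC[C@]3(C)c2c(OCc2ccccc2)c1OCc1ccccc1.[K+]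
F3 | step 9 | trans-fused C6 tert-butyldimethylsilyl enol ether, 14-bromide | CC(C)c1c(Br)c2C=C(O[Si](C)(C)C(C)(C)C)[C@H]3C(C)(C)CCC[C@]3(C)c2c(OCc2ccccc2)c1OCc1ccccc1
F4 | step 9 | trans-fused C14 aryllithium | CC(C)c1c([Li])c2C=C(O[Si](C)(C)C(C)(C)C)[C@H]3C(C)(C)CCC[C@]3(C)c2c(OCc2ccccc2)c1OCc1ccccc1
F5 | step 9 | trans-fused chlorohydrin (both C10' epimers) | CC(C)c1c(C(O)[C@]3(Cl)CC[C@]4(C(C)C)C[C@@H]43)c2C=C(O[Si](C)(C)C(C)(C)C)[C@H]3C(C)(C)CCC[C@]3(C)c2c(OCc2ccccc2)c1OCc1ccccc1
F6 | step 9 | trans-fused alpha-aryl aldehyde | CC(C)c1c([C@]3(C=O)CC[C@]4(C(C)C)C[C@@H]43)c2C=C(O[Si](C)(C)C(C)(C)C)[C@H]3C(C)(C)CCC[C@]3(C)c2c(OCc2ccccc2)c1OCc1ccccc1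
F7 | step 9 | trans-fused ring E aldol dibenzyl ether (C7 drawn as in 22; it is erased later) | CC(C)c1c2c3[C@H](C(=O)[C@H]4C(C)(C)CCC[C@]4(C)c3c(OCc3ccccc3)c1OCc1ccccc1)[C@@H](O)[C@]21CC[C@]2(C(C)C)C[C@@H]21
F8 | step 9 | trans-fused 11,12-catechol | CC(C)c1c2c3[C@H](C(=O)[C@H]4C(C)(C)CCC[C@]4(C)c3c(O)c1O)[C@@H](O)[C@]21CC[C@]2(C(C)C)C[C@@H]21
F9 | step 9 | trans-fused 11,12-quinone | CC(C)C1=C2C=3[C@H](C(=O)[C@H]4C(C)(C)CCC[C@]4(C)C=3C(=O)C1=O)[C@@H](O)[C@]21CC[C@]2(C(C)C)C[C@@H]21
F10 | step 9 | 5-alpha-H epimer of 25 | CC(C)C1=C2C3=C(C(=O)[C@H]4C(C)(C)CCC[C@]4(C)C3=C(O)C1=O)[C@@H](O)[C@]21CC[C@]2(C(C)C)C[C@@H]21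
F11 | step 13 | trimethylsilyl enol ether of 17 (drawn with oxygen cis to C3'; both geometries serve) | C[Si](C)(C)O/C=C1\CC[C@]2(C(C)C)C[C@@H]21
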